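**Plan**

1. Retrosynthesis: remove the two MOM ethers and the silyl ether, then cut ring B at C1'–C2', C2'–C3', C4'–C5' and C5'–C6' into a chromonyl diazo enone and (triisopropylsilyloxy)acetylene.
2. Further cuts: the enone C=C (Wittig), the C2 carbaldehyde back to an ester, ring C at O1–C2 and C2–C3 (oxalate Claisen, dehydration), and the C8–prenyl bond.
3. Forward: ring A is supplied by phloroacetophenone and C-prenylated first, ring C is closed second, the diazo enone arm is grown on C2, and ring B is formed last; the siloxyalkyne is made in a three-step branch from tetrahydrofuran.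
4. Enabling feature: ring B is a resorcinol with oxygen on C2' and C4', meta to each other and ortho/para to the C1'–C2 bond. The ketene carbonyl carbon becomes C2'–OH and the siloxyalkyne carbon becomes C4'–O.
5. Stereochemistry: the target has no stereocentre; only the E geometry of the enone is set (Wittig), and it is consumed when ring B forms.

Key step: step 12

Remark: (triisopropylsilyloxy)acetylene is not assumed to be purchasable and is prepared in steps 9–11.
Abbreviations: prenyl = 3-methylbut-2-en-1-yl; MOM = methoxymethyl.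

**Route**

Step 1
Reactants: 1 2,4,6-trihydroxyacetophenone; 2 prenyl bromide
Product: 3 2,4,6-trihydroxy-3-prenylacetophenone
Conditions: 10% aq KOH, 0 °C
Reagents that add atoms: none
Why: C-alkylation of the phloroglucinol phenolate, which in water reacts with the allylic bromide at ring carbon (C3 and C5 are equivalent), is a long-used entry to mono-C-prenyl phloroacetophenone and forms no stereocentre.

Step 2
Reactants: 3 2,4,6-trihydroxy-3-prenylacetophenone
Product: 4 2-hydroxy-4,6-bis(methoxymethoxy)-3-prenylacetophenone
Conditions: MOMCl (2.2 equiv), i-Pr2NEt, CH2Cl2, 0 → 20 °C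
Reagents that add atoms: chloromethyl methyl ether, COCCl
Why: In this MOM ether formation the 4-OH and the less hindered ortho 6-OH should react, while the 2-OH, chelated to the acetyl carbonyl and flanked by the prenyl group, stays free, which is the arrangement an 8-prenyl chromone requires.

Step 3
Reactants: 4 2-hydroxy-4,6-bis(methoxymethoxy)-3-prenylacetophenone; 5 diethyl oxalate
Product: 6 ethyl 2-hydroxy-5,7-bis(methoxymethoxy)-8-prenyl-4-oxochromane-2-carboxylate (racemic hemiketal, in equilibrium with the open 2,4-diketo ester)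
Conditions: LiN(SiMe3)2 (3.3 equiv), THF, −78 °C; 5, −78 → 0 °C; AcOH quench
Reagents that add atoms: none
Why: Crossed Claisen condensation of the phenolate–enolate dianion with the non-enolisable oxalate should be followed by addition of the freed phenol to the new 2-keto group, giving the hemiketal as a racemate whose sp3 centre is removed in step 4.

Step 4
Reactants: 6 ethyl 2-hydroxy-5,7-bis(methoxymethoxy)-8-prenyl-4-oxochromane-2-carboxylate
Product: 7 ethyl 5,7-bis(methoxymethoxy)-8-prenyl-4-oxochromene-2-carboxylate
Conditions: SOCl2, pyridine, CH2Cl2, 0 °C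
Reagents that add atoms: none
Why: Dehydration of the tertiary hemiketal through its chlorosulfite (ionisation assisted by the ring oxygen, proton loss from C3) should complete the γ-pyrone of ring C under buffered aprotic conditions that spare the MOM acetals and the prenyl alkene.

Step 5
Reactants: 7 ethyl 5,7-bis(methoxymethoxy)-8-prenyl-4-oxochromene-2-carboxylate
Product: 8 2-(hydroxymethyl)-5,7-bis(methoxymethoxy)-8-prenylchromen-4-one
Conditions: NaBH4, MeOH–THF, 0 °C
Reagents that add atoms: none
Why: Chemoselective borohydride reduction is expected because the 2-carboxylate, activated by the adjacent ring oxygen, is reduced much faster than the vinylogous-ester carbonyl at C4, an established way to 2-hydroxymethylchromones.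

Step 6
Reactants: 8 2-(hydroxymethyl)-5,7-bis(methoxymethoxy)-8-prenylchromen-4-one
Product: 9 5,7-bis(methoxymethoxy)-8-prenyl-4-oxochromene-2-carbaldehyde
Conditions: Dess–Martin periodinane, CH2Cl2, 0 → 20 °C
Reagents that add atoms: none
Why: Dess–Martin oxidation of the allylic-type primary alcohol should stop at the aldehyde under near-neutral conditions tolerated by MOM ethers and the trisubstituted alkene.

Step 7
Reactants: 9 5,7-bis(methoxymethoxy)-8-prenyl-4-oxochromene-2-carbaldehyde; 10 1-(triphenylphosphoranylidene)propan-2-one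
Product: 11 (E)-4-[5,7-bis(methoxymethoxy)-8-prenyl-4-oxochromen-2-yl]but-3-en-2-one
Conditions: CH2Cl2, 20 °C
Reagents that add atoms: none
Why: Wittig olefination with the stabilised acyl ylide should engage only the aldehyde and give the E enone.

Step 8
Reactants: 11 (E)-4-[5,7-bis(methoxymethoxy)-8-prenyl-4-oxochromen-2-yl]but-3-en-2-one
Product: 13 (E)-1-diazo-4-[5,7-bis(methoxymethoxy)-8-prenyl-4-oxochromen-2-yl]but-3-en-2-one, via trifluoroacetyl diketone 12 (not isolated)
Conditions: LiN(SiMe3)2 (1.1 equiv), THF, −78 °C; CF3CO2CH2CF3; cold 5% aq HCl work-up; then MsN3, Et3N, H2O (1 equiv), MeCN, 20 °C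
Reagents that add atoms: methanesulfonyl azide, CS(=O)(=O)N=[N+]=[N-]; 2,2,2-trifluoroethyl trifluoroacetate, O=C(OCC(F)(F)F)C(F)(F)F (its CF3CO group is carried only in 12)
Why: In this detrifluoroacetylative diazo transfer, kinetic deprotonation of the methyl group (the only enolisable site) and trifluoroacetylation activate the α' carbon, to which the sulfonyl azide transfers N2 with loss of the trifluoroacetyl group; this is the standard route to α'-diazo enones and avoids pyrazoline formation.

Step 9
Reactants: 14 tetrahydrofuran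
Product: 16 triisopropyl(vinyloxy)silane, via lithium ethenolate 15 (not isolated)
Conditions: n-BuLi, THF (solvent and reactant), 25 °C, 16 h; then i-Pr3SiOTf, −78 → 0 °C
Reagents that add atoms: triisopropylsilyl trifluoromethanesulfonate, CC(C)[Si](OS(=O)(=O)C(F)(F)F)(C(C)C)C(C)C
Why: The known cycloreversion of 2-lithiotetrahydrofuran gives ethene and the lithium enolate of acetaldehyde, which the silyl triflate should capture on oxygen (silyl enol ether formation).

Step 10
Reactants: 16 triisopropyl(vinyloxy)silane
Product: 18 (2-bromovinyloxy)triisopropylsilane (Z/E mixture, Z expected to predominate), via dibromo ether 17 (not isolated)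
Conditions: Br2, CH2Cl2, −78 °C; then Et3N, −78 → 20 °C
Reagents that add atoms: bromine, BrBr
Why: Bromine addition to the enol ether followed by amine-induced loss of HBr from the α-bromo ether (addition–elimination) is the known route to 2-bromovinyl ethers, and the bulky silyl group should resist loss as silyl bromide; both alkene isomers serve in step 11.

Step 11
Reactants: 18 (2-bromovinyloxy)triisopropylsilane
Product: 20 (triisopropylsilyloxy)acetylene, via lithium acetylide 19 (not isolated)
Conditions: LiN(i-Pr)2 (2.2 equiv), THF, −78 °C; H2O quench at −78 °C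
Reagents that add atoms: none
Why: Proposed new method: two equivalents of the hindered amide should remove HBr (anti elimination from the Z isomer, α-lithiation and Fritsch–Buttenberg–Wiechell-type hydrogen shift from the E isomer) and hold the alkyne as its lithium acetylide until the cold quench, the bulky triisopropylsilyl group shielding silicon from amide attack and from O-to-C silyl transfer; the closest known reaction type is the NaNH2 or LiN(i-Pr)2 dehydrohalogenation of 2-halovinyl alkyl ethers to alkoxyacetylenes.

Step 12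
Reactants: 13 (E)-1-diazo-4-[5,7-bis(methoxymethoxy)-8-prenyl-4-oxochromen-2-yl]but-3-en-2-one; 20 (triisopropylsilyloxy)acetylene
Product: 25 2-[2-hydroxy-4-(triisopropylsilyloxy)phenyl]-5,7-bis(methoxymethoxy)-8-prenylchromen-4-one, via vinylketene 21 (not isolated), via vinylcyclobutenone 22 (not isolated), via dienylketene 23 (not isolated), via cyclohexadienone 24 (not isolated)
Conditions: 20 (2.5 equiv), ClCH2CH2Cl, degassed, 440 nm LEDs, 20 °C until N2 evolution ends; then 80 °C in the dark
Reagents that add atoms: none
Why: Light should expel N2 from 13 and the alkenyl group should shift to the former diazo carbon (Wolff rearrangement, forming C5'–C6') to give vinylketene 21, whose carbonyl carbon is attacked by the nucleophilic CH carbon of 20 in a polarised [2+2] addition (C2'–C3' and C4'–C5') to give cyclobutenone 22. Heating should open 22 by 4π electrocyclisation to dienylketene 23, which closes ring B by 6π electrocyclisation between the ketene carbon and the chromone-bearing alkene carbon (C1'–C2') and tautomerises from dienone 24 to the phenol. The closest known reaction type is the Danheiser benzannulation in its photochemical Wolff form, in which unsaturated α-diazo ketones and siloxyalkynes give resorcinol monosilyl ethers. No stereocentre results, since the sp3 carbons of 22 and 24 are erased on aromatisation. The regiochemistry needed (silyloxy group para to C1' and meta to the new 2'-OH) is secured by the ynol-ether polarisation, and reversible ring opening of 22 returns any ketene of the wrong geometry to the productive path. Chemoselectivity is secured by light that only the diazo enone absorbs, which spares the chromone and the prenyl alkene, by MOM capping of both ring A phenols and by the excess of alkyne that outruns ketene capture by the product phenol.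

Step 13
Reactants: 25 2-[2-hydroxy-4-(triisopropylsilyloxy)phenyl]-5,7-bis(methoxymethoxy)-8-prenylchromen-4-one
Product: 27 2-(2,4-dihydroxyphenyl)-5,7-dihydroxy-8-prenylchromen-4-one (target), via desilylated flavone 26 (not isolated)
Conditions: Bu4NF, THF, 0 °C; then 3 M HCl, MeOH, 40 °C
Reagents that add atoms: none
Why: Fluoride cleavage of the aryl silyl ether followed by acid-catalysed transacetalisation of the two MOM ethers to methanol should release all four phenols, the acid stage being kept mild and short so that the prenyl group does not cyclise onto the freed 7-OH.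

**Compound list**

1 | 2,4,6-trihydroxyacetophenone | CC(=O)c1c(O)cc(O)cc1O | starting material
2 | prenyl bromide (1-bromo-3-methylbut-2-ene) | CC(C)=CCBr | starting material
3 | 2,4,6-trihydroxy-3-prenylacetophenone | CC(=O)c1c(O)cc(O)c(CC=C(C)C)c1O | intermediate
4 | 2-hydroxy-4,6-bis(methoxymethoxy)-3-prenylacetophenone | CC(=O)c1c(OCOC)cc(OCOC)c(CC=C(C)C)c1O | intermediate
5 | diethyl oxalate | CCOC(=O)C(=O)OCC | starting material
6 | ethyl 2-hydroxy-5,7-bis(methoxymethoxy)-8-prenyl-4-oxochromane-2-carboxylate (racemic) | CCOC(=O)C1(O)CC(=O)c2c(OCOC)cc(OCOC)c(CC=C(C)C)c2O1 | intermediate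
7 | ethyl 5,7-bis(methoxymethoxy)-8-prenyl-4-oxochromene-2-carboxylate | CCOC(=O)c1cc(=O)c2c(OCOC)cc(OCOC)c(CC=C(C)C)c2o1 | intermediate
8 | 2-(hydroxymethyl)-5,7-bis(methoxymethoxy)-8-prenylchromen-4-one | OCc1cc(=O)c2c(OCOC)cc(OCOC)c(CC=C(C)C)c2o1 | intermediate
9 | 5,7-bis(methoxymethoxy)-8-prenyl-4-oxochromene-2-carbaldehyde | O=Cc1cc(=O)c2c(OCOC)cc(OCOC)c(CC=C(C)C)c2o1 | intermediate
10 | 1-(triphenylphosphoranylidene)propan-2-one | CC(=O)C=P(c1ccccc1)(c1ccccc1)c1ccccc1 | starting material
11 | (E)-4-[5,7-bis(methoxymethoxy)-8-prenyl-4-oxochromen-2-yl]but-3-en-2-one | CC(=O)/C=C/c1cc(=O)c2c(OCOC)cc(OCOC)c(CC=C(C)C)c2o1 | intermediate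
12 | (E)-1,1,1-trifluoro-6-[5,7-bis(methoxymethoxy)-8-prenyl-4-oxochromen-2-yl]hex-5-ene-2,4-dione | O=C(CC(=O)/C=C/c1cc(=O)c2c(OCOC)cc(OCOC)c(CC=C(C)C)c2o1)C(F)(F)F | intermediate
13 | (E)-1-diazo-4-[5,7-bis(methoxymethoxy)-8-prenyl-4-oxochromen-2-yl]but-3-en-2-one | [N-]=[N+]=CC(=O)/C=C/c1cc(=O)c2c(OCOC)cc(OCOC)c(CC=C(C)C)c2o1 | intermediate
14 | tetrahydrofuran | C1CCOC1 | starting material
15 | lithium ethenolate (lithium enolate of acetaldehyde) | [Li+].[O-]C=C | intermediate
16 | triisopropyl(vinyloxy)silane | C=CO[Si](C(C)C)(C(C)C)C(C)C | intermediate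
17 | (1,2-dibromoethoxy)triisopropylsilane (racemic) | BrCC(Br)O[Si](C(C)C)(C(C)C)C(C)C | intermediate
18 | (2-bromovinyloxy)triisopropylsilane (Z isomer drawn; E isomer also present and used) | Br/C=C\O[Si](C(C)C)(C(C)C)C(C)C | intermediate
19 | lithium (triisopropylsilyloxy)acetylide | [Li]C#CO[Si](C(C)C)(C(C)C)C(C)C | intermediate
20 | (triisopropylsilyloxy)acetylene | C#CO[Si](C(C)C)(C(C)C)C(C)C | intermediate
21 | (E)-4-[5,7-bis(methoxymethoxy)-8-prenyl-4-oxochromen-2-yl]buta-1,3-dien-1-one (vinylketene) | O=C=C/C=C/c1cc(=O)c2c(OCOC)cc(OCOC)c(CC=C(C)C)c2o1 | intermediate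
22 | 4-[(E)-2-(5,7-bis(methoxymethoxy)-8-prenyl-4-oxochromen-2-yl)vinyl]-3-(triisopropylsilyloxy)cyclobut-2-en-1-one (racemic) | O=C1C=C(O[Si](C(C)C)(C(C)C)C(C)C)C1/C=C/c1cc(=O)c2c(OCOC)cc(OCOC)c(CC=C(C)C)c2o1 | intermediate
23 | 6-[5,7-bis(methoxymethoxy)-8-prenyl-4-oxochromen-2-yl]-3-(triisopropylsilyloxy)hexa-1,3,5-trien-1-one (dienylketene; ketene carbon and alkenyl group cis about the central C=C, terminal C=C of E geometry) | O=C=C/C(O[Si](C(C)C)(C(C)C)C(C)C)=C\C=C\c1cc(=O)c2c(OCOC)cc(OCOC)c(CC=C(C)C)c2o1 | intermediate
24 | 6-[5,7-bis(methoxymethoxy)-8-prenyl-4-oxochromen-2-yl]-3-(triisopropylsilyloxy)cyclohexa-2,4-dien-1-one (racemic) | O=C1C=C(O[Si](C(C)C)(C(C)C)C(C)C)C=CC1c1cc(=O)c2c(OCOC)cc(OCOC)c(CC=C(C)C)c2o1 | intermediate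
25 | 2-[2-hydroxy-4-(triisopropylsilyloxy)phenyl]-5,7-bis(methoxymethoxy)-8-prenylchromen-4-one | CC(C)=CCc1c(OCOC)cc(OCOC)c2c(=O)cc(-c3ccc(O[Si](C(C)C)(C(C)C)C(C)C)cc3O)oc12 | intermediate
26 | 2-(2,4-dihydroxyphenyl)-5,7-bis(methoxymethoxy)-8-prenylchromen-4-one | CC(C)=CCc1c(OCOC)cc(OCOC)c2c(=O)cc(-c3ccc(O)cc3O)oc12 | intermediate
27 | 2-(2,4-dihydroxyphenyl)-5,7-dihydroxy-8-prenylchromen-4-one | CC(C)=CCc1c(O)cc(O)c2c(=O)cc(-c3ccc(O)cc3O)oc12 | target

**Step count and risks**

Total step count: 13. Longest linear sequence: 10 steps (steps 1–8, 12 and 13); the alkyne branch is steps 9–11.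

Steps most likely to fail:

1. Step 11. The amide base may attack silicon, the lithium acetylide may suffer silyl transfer or decomposition, or the carbenoid pathway may divert material, so that the silyl ynol ether is lost. The fallback sets out from 13 and comes back to the route at 27. 13 is irradiated and then heated as in step 12 with tert-butoxyacetylene, an ynol ether whose preparation and ketene [2+2] chemistry are established, to give 2-(4-tert-butoxy-2-hydroxyphenyl)-5,7-bis(methoxymethoxy)-8-prenylchromen-4-one F1. HCl in MeOH then cleaves the tert-butyl ether and both MOM ethers to give 27.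

2. Step 12. The chromone may absorb stray light and undergo its own photoreactions, the vinylketene may dimerise or be captured by the product phenol, or the thermal ring opening and closure may stall at the cyclobutenone. The fallback sets out from 4 and comes back at 27 by a classical flavone construction that forms ring C around a ready-made ring B.
   - 2,4-Dihydroxybenzaldehyde is protected (NaH, MOMCl, DMF) as 2,4-bis(methoxymethoxy)benzaldehyde F2.
   - Claisen–Schmidt condensation of 4 with F2 (KOH, EtOH) gives (E)-1-[2-hydroxy-4,6-bis(methoxymethoxy)-3-prenylphenyl]-3-[2,4-bis(methoxymethoxy)phenyl]prop-2-en-1-one F3.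
   - NaOAc in hot EtOH closes it to racemic 2-[2,4-bis(methoxymethoxy)phenyl]-5,7-bis(methoxymethoxy)-8-prenylchroman-4-one F4.
   - DDQ in dioxane dehydrogenates this to 2-[2,4-bis(methoxymethoxy)phenyl]-5,7-bis(methoxymethoxy)-8-prenylchromen-4-one F5.
   - HCl in MeOH gives 27.

3. Step 8. The lithium enolate may add to the enone or chromone of a second molecule, or the base may open the pyranone, before trifluoroacetylation occurs. The fallback sets out from 9 and comes back at 13 without strong base. Knoevenagel–Doebner condensation of 9 with malonic acid (pyridine, cat. β-alanine, 80 °C) gives (E)-3-[5,7-bis(methoxymethoxy)-8-prenyl-4-oxochromen-2-yl]acrylic acid F6. Isobutyl chloroformate and N-methylmorpholine (THF, −15 °C) convert it into (E)-3-[5,7-bis(methoxymethoxy)-8-prenyl-4-oxochromen-2-yl]acryloyl isobutyl carbonate F7, which acylates ethereal diazomethane at 0 °C to give 13.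

**Further compounds**

F1 | step 11 | 2-(4-tert-butoxy-2-hydroxyphenyl)-5,7-bis(methoxymethoxy)-8-prenylchromen-4-one | CC(C)=CCc1c(OCOC)cc(OCOC)c2c(=O)cc(-c3ccc(OC(C)(C)C)cc3O)oc12
F2 | step 12 | 2,4-bis(methoxymethoxy)benzaldehyde | COCOc1ccc(C=O)c(OCOC)c1
F3 | step 12 | (E)-1-[2-hydroxy-4,6-bis(methoxymethoxy)-3-prenylphenyl]-3-[2,4-bis(methoxymethoxy)phenyl]prop-2-en-1-one | COCOc1ccc(/C=C/C(=O)c2c(OCOC)cc(OCOC)c(CC=C(C)C)c2O)c(OCOC)c1
F4 | step 12 | 2-[2,4-bis(methoxymethoxy)phenyl]-5,7-bis(methoxymethoxy)-8-prenylchroman-4-one (racemic) | COCOc1ccc(C2CC(=O)c3c(OCOC)cc(OCOC)c(CC=C(C)C)c3O2)c(OCOC)c1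
F5 | step 12 | 2-[2,4-bis(methoxymethoxy)phenyl]-5,7-bis(methoxymethoxy)-8-prenylchromen-4-one | COCOc1ccc(-c2cc(=O)c3c(OCOC)cc(OCOC)c(CC=C(C)C)c3o2)c(OCOC)c1
F6 | step 8 | (E)-3-[5,7-bis(methoxymethoxy)-8-prenyl-4-oxochromen-2-yl]acrylic acid | OC(=O)/C=C/c1cc(=O)c2c(OCOC)cc(OCOC)c(CC=C(C)C)c2o1
F7 | step 8 | (E)-3-[5,7-bis(methoxymethoxy)-8-prenyl-4-oxochromen-2-yl]acryloyl isobutyl carbonate | CC(C)COC(=O)OC(=O)/C=C/c1cc(=O)c2c(OCOC)cc(OCOC)c(CC=C(C)C)c2o1
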